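Which flask turns the most first end groups into links, and how much?

| setting | cedar | larch | birch |
|---|---|---|---|
| first end groups | 10 mM (fed, over 6.0 min) | 10 mM | 10 mM |
| third end groups | 5.00 mM | 5.00 mM (fed, over 6.0 min) | 5.00 mM |
| gas | 0.83 mM (held) | 0.83 mM (held) | 0.83 mM (held) |
| time | 15 min | 15 min | 15 min |
| remark | all else is in the flask from the start; the feed brings no volume worth counting | all else is in the flask from the start; the feed brings no volume worth counting | everything together at the start |

    gas ⇌ second end groups, rate k1*(csat - [second end groups]) (k1 = 0.37 s⁻¹, csat = 0.83 mM)
    first end groups + second end groups → links (k2 = 30 M⁻¹ s⁻¹)
    second end groups + third end groups → links of the second sort (k3 = 1.8 M⁻¹ s⁻¹)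
    links ⇌ isomer of the product (K4 = 0.81, k4 = 0.021 s⁻¹)
    2 first end groups → self-condensation product (k5 = 2.5 M⁻¹ s⁻¹)

- the best flask by amount of links, in percent of the first end groups charged; "all alike" if 1.5 percentage points covers them all (cedar / larch / birch / all alike)
- amount of links at the end, in percent of the first end groups charged, cedar
- amount of links at the end, in percent of the first end groups charged, larch
- amount of links at the end, in percent of the first end groups charged, birch

- percent here means first end groups units held: one self-condensation product counts as two
- where a step has two of a species, its rate is k times that concentration squared, and two are used at each turn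
- at the start none of second end groups is dissolved
- run time (cedar): 15 min

1. I count exit rates for a first end group. With second end groups at saturation it leaves for links at 1.49 min⁻¹, but at the full charge it leaves for self-condensation at 3.00 min⁻¹, which is faster. The two exits are equal at 4.98 mM, which I call the crossing level.

2. Links also draw down second end groups, whose uptake constant equals this draw at 12.3 mM of first end groups. So the link exit is slowed by a gas factor, 0.552 at the charge. The draw by third end groups is far smaller than the draw by first end groups at the charge, so I drop it.

3. At level c, the share going to links (the selectivity) is 1/(1 + (c/crossing level)(1 + c/gas level)), where the gas level is the figure in step 2.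

4. Larch and birch start at the full charge, with share 0.216. Their level then falls towards zero, and the yield is the mean share over that fall, which I take from two levels: 0.624 at 2.50 mM and 0.292 at 7.50 mM. Their mean is 0.458.

5. Cedar's feed of 1.67 mM min⁻¹ has to balance both exits. Without the gas factor that happens at 0.939 mM, where the factor is 0.929. With the factor, the balance moves to 0.989 mM, so cedar's share is 0.823.

6. The relaxation half-life of links and isomer, 0.246 min, is short against the time, so links keep 0.552 of that pool.

I expect cedar, with cedar 45.5 %, larch 25.3 % and birch 25.3 %.

The forecast says cedar, with 46 % (43 % to 49 %), 25.5 % (23 % to 28 %) and 25.2 % (23 % to 28 %), holding that “feeding the third end groups (larch) barely changes anything compared with birch”. For cedar my figure stands a little below the forecast's, and where the forecast gives larch and birch separate figures, my reckoning gives both the same one.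

The simulation gives cedar: 46.1 %, 25.2 % and 25.0 %.

At 6.00 min cedar held first end groups at 1.00 mM, where the share reads 0.822, far above the 0.216 of birch's full charge. Links plus isomer end at 83.5 % in cedar and 45.3 % in birch.

The neighbour is birch with 4.0 mM of first end groups. Its shares are 0.822 at 1.00 mM and 0.572 at 3.00 mM, whose mean gives 38.5 % links. The simulation gives 37.5 %.

All constants were drawn at random within sensible limits; the result is computed.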